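# Hierochin B by oxidative ring contraction of a 2-aryl-2H-chromene

## Analysis of the target

Hierochin B (11) is a 2,3-dihydrobenzofuran neolignan. Benzene ring A is fused through C3a and C7a to the dihydrofuran ring (O1, C2, C3); ring B (3,4-dimethoxyphenyl) sits on C2, a hydroxymethyl group on C3, a methoxy group on C7 and an (E)-3-hydroxyprop-1-enyl chain on C5. The only stereocentres are the adjacent C2 (S) and C3 (R), and ring B and the hydroxymethyl arm are trans on the five-membered ring. C2 is a benzylic ether carbon activated by the para-methoxy group of ring B, so C2–O1 can ionise in strong acid. The cinnamyl alcohol chain is sensitive to acid and to electrophilic oxidants. The difficulty is the absolute configuration of two contiguous stereocentres, since the trans preference of the ring fixes them only relative to each other. The plan rests on C3, which carries C3a of ring A and a one-carbon oxygenated arm. Such a carbon is what a 1,2-shift of the ring A carbon C4a across the C3=C4 bond of a 2-aryl-2H-chromene leaves behind, with the former C4 pushed out of the ring at the acetal oxidation level, so a single stereocentre, C2 of the chromene, can dictate C3.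

## Retrosynthetic reasoning

**11 to 10, then 10 to 8 and 9.** The first cut is the C5–alkenyl bond, after the silyl ether 10 is recognised as the protected form of 11. The chain is removed first because an electron-rich styrene would compete with the ring alkene for the electrophilic oxidant of the key step. A bromine atom at C5, inert to everything earlier, stands in for it. The cut gives bromo alcohol 8 and alkenyl boronate 9, which already holds the E double bond and the allylic oxygen. The forward reaction is an sp2–sp2 cross-coupling with retention of alkene geometry, followed by desilylation.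

**8 to 7 to 6.** No skeletal bond is cut here. The hydroxymethyl carbon of 8 is traced through aldehyde 7 to dimethyl acetal 6, because a 1,2-shift onto C3 leaves the migration origin at the aldehyde oxidation level. The forward steps must unmask and reduce the aldehyde without ionising C2–O1. C3 of 7 is epimerisable, but trans is the more stable arrangement, so equilibration can only help.

**6 to 4 (key disconnection).** The C3–C3a bond of 6 is cut and C3a is reconnected to the acetal carbon. This expands the dihydrofuran to the pyran ring of chromene 4, in which the acetal carbon is C4 and C3a is C4a. Cutting O1–C2 or C2–C3 instead would lead to open-chain precursors in which both stereocentres must be set independently. Chromene 4 has only C2 and a flat C3=C4 bond. The forward reaction must add an electrophile to C3 anti to ring B, then let ring A displace it with inversion while C4 is captured as an acetal.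

**4 to 3.** The C3–H bond of 4 is traced to a formyl group in 3. The extra carbon is the price of the catalytic assembly of the chromene, which needs a conjugated aldehyde as activating group. It must be removed without moving the C3=C4 bond and without touching C2.

**3 to 1 and 2.** O1–C2 and C3–C4 are cut. This gives salicylaldehyde 1, which carries the bromine and the ring A methoxy group, and cinnamaldehyde 2, which carries ring B. In the forward sense a chiral secondary amine activates 2, the phenol oxygen of 1 adds to its β-carbon and an aldol condensation closes the pyran. This is the only step in which a catalyst sets a stereocentre.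

## Alternatives that were turned down

**Alternative 1:** Two aryl–carbon bonds, C2–ring B and C3–C3a, are cut in an open chain and no ring is cut. In the forward key step a lithiated ring B adds to the boron of a (Z)-alkenyl boronic ester carrying the silyloxymethyl arm. Pd(OAc)2 (divalent palladium precatalyst) with a chiral ferrocenyl bisphosphine then couples the boronate with a protected ring A aryl bromide. Ring B shifts from boron to C2 while palladium delivers ring A to C3, giving the anti boronate A1.
- For: one catalytic step sets both stereocentres under catalyst control from three simple fragments, and no migratory aptitude has to be trusted. On both points it is stronger than the chosen plan.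
- Against: A1 is still acyclic. The C–B bond must be oxidised, the ring A oxygen unmasked and the benzylic alcohol displaced to close O1–C2. Ring A must carry a protected phenol and a protected aldehyde, and the chain must still be built from that aldehyde by olefination and reduction. A hindered ortho-alkoxy aryl bromide and a β-substituted alkenyl boronate are demanding partners for this coupling.
- Comparison: the step count is about twice that of the chosen route, which needs no protecting group on ring A and lets C2 set C3.

**Alternative 2:** Ring A itself is cut, at C3a–C7a and C6–C7, and traced to a furan and an alkynyl ether. The open-chain ethynyl ether A2, with both stereocentres in place, is treated with Ph3PAuNTf2 (monovalent gold). The furan carbon attacks the oxygen-bearing alkyne carbon, which closes the dihydrofuran, and the furan reorganises into the benzene ring with its oxygen delivered to C7, giving phenol A3.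
- For: the step is mild and atom-economic, the substitution pattern of ring A is unambiguous, and the C7 hydroxyl is ready for methylation. Its neutral conditions are kinder to ring B than an electrophilic oxidation.
- Against: the key step creates no stereocentre, so C2 and C3 must both be set beforehand in an acyclic precursor. The ethynyl ether of a secondary benzylic alcohol on an electron-rich arene is prone to sigmatropic rearrangement and ionisation. A 2,4-disubstituted furan is not a simple building block. A3 still needs methylation, differentiation of two primary silyl ethers and a three-step homologation of the C5 arm.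
- Comparison: the chosen route reaches the ring system with the chain handle and the methoxy group already in place, and one stereocentre does the work of two.

**Alternative 3:** Ring A is again cut, at C3a–C4 and C7–C7a, and the dihydrofuran is kept intact as a lactone. The silyl ketene acetal A4 of that lactone adds on heating as an electron-rich dienophile to the bromopyrone ester A5. Decarboxylation of the bridged adduct and loss of the silyloxy group aromatise it to A6.
- For: both stereocentres sit in a robust trans lactone that can be made by established asymmetric methods, and the benzannulation does not touch them. The polarity of the partners fixes the regiochemistry. On stereochemical security it is safer than a cationic rearrangement.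
- Against: A4 is a ketene acetal whose reacting carbon sits next to a branched ring carbon, which makes it a hindered dienophile. A6 has bromine at C7 where the target has methoxy, so a C–O coupling ortho to O1 is needed. The ester must go through reduction, olefination and a second reduction to reach the propenol. With the lactone synthesis this is well over ten steps.
- Comparison: the chosen route trades that security for brevity, derives C3 stereospecifically from C2, and has a thermodynamic safety net at aldehyde 7.

Key step: step 3

## Remarks on the chemistry

- The facial sense in step 1 is assigned from the usual shielding model for iminium ions of 2-(diarylsilyloxymethyl)pyrrolidines and was not checked against a reported case. If it proved opposite, the (R)-configured catalyst would be used and nothing else changes.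
- Compounds 1, 2 and 9 are taken as purchased.

## Route

Step 1
Reactants: 1 5-bromo-2-hydroxy-3-methoxybenzaldehyde; 2 (E)-3-(3,4-dimethoxyphenyl)prop-2-enal
Product: 3 (2R)-6-bromo-2-(3,4-dimethoxyphenyl)-8-methoxy-2H-chromene-3-carbaldehyde
Conditions: (S)-2-[diphenyl(trimethylsilyloxy)methyl]pyrrolidine (20 mol%), 2-nitrobenzoic acid (20 mol%), 4 Å MS, PhMe, rt, dark
Reagents that add atoms: none
Why: Aminocatalytic domino oxa-Michael–aldol condensation: 2 reacts as its (E)-iminium ion, the phenol oxygen of 1 adds to C-beta, and the resulting enamine closes onto the aryl aldehyde with loss of water to give the chromene. The diphenyl(silyloxy)methyl group shields one face of the iminium ion, so oxygen should enter from the open Si face of C-beta and give the R descriptor at C2. This is the same spatial arrangement as in (S)-4; the descriptor changes only because C3 loses its priority over ring B when the formyl group is removed.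

Step 2
Reactants: 3 (2R)-6-bromo-2-(3,4-dimethoxyphenyl)-8-methoxy-2H-chromene-3-carbaldehyde
Product: 4 (2S)-6-bromo-2-(3,4-dimethoxyphenyl)-8-methoxy-2H-chromene
Conditions: RhCl(PPh3)3 (1.1 equiv), PhMe, 90 °C, Ar, dark
Reagents that add atoms: none
Why: Tsuji–Wilkinson decarbonylation: the formyl C–H bond adds oxidatively to monovalent rhodium, carbon monoxide de-inserts, and reductive elimination forms the C3–H bond with retention, so the double bond stays between C3 and C4 and C2 is not touched. Rhodium ends as RhCl(CO)(PPh3)2, so a full equivalent is used, which keeps the temperature moderate; the C–Br bond should be inert under these conditions.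

Step 3
Reactants: 4 (2S)-6-bromo-2-(3,4-dimethoxyphenyl)-8-methoxy-2H-chromene
Product: 6 (2S,3S)-5-bromo-2-(3,4-dimethoxyphenyl)-3-(dimethoxymethyl)-7-methoxy-2,3-dihydro-1-benzofuran, via trans-3-iodanyl-4-methoxychromane 5 (not isolated)
Conditions: PhI(OH)OTs (1.2 equiv), MeOH/HC(OMe)3 (1:1), −20 → 0 °C, dark
Reagents that add atoms: methanol, CO
Why: Proposed new method: in methanol PhI(OH)OTs is an electrophile of trivalent iodine that should add to C3 of the electron-rich C3=C4 bond of 4 on the face away from ring B, while methanol caps the C4 cation, which O1 stabilises through ring A, from the opposite face to give the all-trans adduct 5. In the all-equatorial half-chair of 5 the C3–I bond is antiperiplanar to C4–C4a, so the ipso carbon C4a, activated by the ortho oxygen O1, bridges to C3 as iodobenzene leaves; the spiro phenonium ion then opens to the methoxy-stabilised C4 cation, which methanol traps as dimethyl acetal 6. The closest known reaction type is the ring contraction of 1,2-dihydronaphthalenes to trans-indane acetals, and of 2-arylchroman-4-ones to 2-aryl-2,3-dihydrobenzofuran-3-carboxylates, with PhI(OH)OTs or Tl(NO3)3 (trivalent thallium); a 2-aryl-2H-chromene without oxygen at C4 is not known to have been used. The dihydrofuran ring is closed not by a cyclisation but by the suprafacial 1,2-shift, formally a 3-exo-tet attack of C4a on C3 followed by cleavage of C4–C4a. The new stereocentre C3 is controlled by C2: iodine enters anti to ring B and is displaced with inversion, so the acetal carbon ends trans to ring B, (2S,3S). The step needs Markovnikov regioselectivity, which O1 secures, and migration of ring A rather than of ring B or substitution by solvent, which the equatorial C–I bond and the oxocarbenium ion formed only by the ring A shift should favour. It also needs no dehydrogenation of the pyran ring, and here it helps that neither H2 nor H4 is anti to iodine in 5.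

Step 4
Reactants: 6 (2S,3S)-5-bromo-2-(3,4-dimethoxyphenyl)-3-(dimethoxymethyl)-7-methoxy-2,3-dihydro-1-benzofuran
Product: 7 (2S,3S)-5-bromo-2-(3,4-dimethoxyphenyl)-7-methoxy-2,3-dihydro-1-benzofuran-3-carbaldehyde
Conditions: 1 M HCl, THF, 0 °C → rt; crude product used at once
Reagents that add atoms: water, O
Why: Acid hydrolysis of a dimethyl acetal through the methoxy-stabilised oxocarbenium ion, which should be fast enough in dilute acid that the benzylic C2–O1 bond does not ionise. C3 is now epimerisable, but trans is the more stable arrangement, and ring opening by β-elimination of O1 would be the reverse of a 5-endo-trig closure, so the configuration from step 3 should persist.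

Step 5
Reactants: 7 (2S,3S)-5-bromo-2-(3,4-dimethoxyphenyl)-7-methoxy-2,3-dihydro-1-benzofuran-3-carbaldehyde
Product: 8 [(2S,3R)-5-bromo-2-(3,4-dimethoxyphenyl)-7-methoxy-2,3-dihydro-1-benzofuran-3-yl]methanol
Conditions: NaBH4, MeOH, −20 → 0 °C
Reagents that add atoms: none
Why: Hydride reduction of the aldehyde, run cold and briefly so that C3 is not enolised. The descriptor at C3 changes from S to R only because the hydroxymethyl group ranks below C2.

Step 6
Reactants: 8 [(2S,3R)-5-bromo-2-(3,4-dimethoxyphenyl)-7-methoxy-2,3-dihydro-1-benzofuran-3-yl]methanol; 9 tert-butyldimethyl{[(2E)-3-(4,4,5,5-tetramethyl-1,3,2-dioxaborolan-2-yl)prop-2-en-1-yl]oxy}silane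
Product: 10 [(2S,3R)-5-[(1E)-3-(tert-butyldimethylsilyloxy)prop-1-en-1-yl]-2-(3,4-dimethoxyphenyl)-7-methoxy-2,3-dihydro-1-benzofuran-3-yl]methanol
Conditions: PdCl2(dppf) (5 mol%), K2CO3 (3 equiv), 1,4-dioxane/H2O (4:1), 80 °C
Reagents that add atoms: none
Why: Suzuki–Miyaura coupling: zerovalent palladium inserts into the C5–Br bond, the alkenyl group of 9 is transferred with retention of the E geometry, and reductive elimination forms the C5–alkenyl bond. The free primary alcohol and the silyl ether tolerate aqueous carbonate, and neither stereocentre is near the reacting site.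

Step 7
Reactants: 10 [(2S,3R)-5-[(1E)-3-(tert-butyldimethylsilyloxy)prop-1-en-1-yl]-2-(3,4-dimethoxyphenyl)-7-methoxy-2,3-dihydro-1-benzofuran-3-yl]methanol
Product: 11 hierochin B, (2E)-3-[(2S,3R)-2-(3,4-dimethoxyphenyl)-3-(hydroxymethyl)-7-methoxy-2,3-dihydro-1-benzofuran-5-yl]prop-2-en-1-ol
Conditions: Bu4NF (1.2 equiv), THF, 0 °C → rt
Reagents that add atoms: none
Why: Fluoride cleavage of the Si–O bond, driven by the strength of the Si–F bond. The conditions are mild enough for the cinnamyl alcohol and for C2–O1.

## Compound list

1 | 5-bromo-2-hydroxy-3-methoxybenzaldehyde | COc1cc(Br)cc(C=O)c1O | starting material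
2 | (E)-3-(3,4-dimethoxyphenyl)prop-2-enal | COc1ccc(/C=C/C=O)cc1OC | starting material
3 | (2R)-6-bromo-2-(3,4-dimethoxyphenyl)-8-methoxy-2H-chromene-3-carbaldehyde | COc1ccc([C@@H]2C(C=O)=Cc3cc(Br)cc(OC)c3O2)cc1OC | intermediate
4 | (2S)-6-bromo-2-(3,4-dimethoxyphenyl)-8-methoxy-2H-chromene | COc1ccc([C@@H]2C=Cc3cc(Br)cc(OC)c3O2)cc1OC | intermediate
5 | (2R,3S,4R)-6-bromo-2-(3,4-dimethoxyphenyl)-4,8-dimethoxy-3-[phenyl(tosyloxy)-λ3-iodanyl]chromane (ring B and iodine trans, iodine and 4-methoxy trans) | COc1ccc([C@@H]2[C@@H](I(c3ccccc3)OS(=O)(=O)c3ccc(C)cc3)[C@H](OC)c3cc(Br)cc(OC)c3O2)cc1OC | intermediate (not isolated)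
6 | (2S,3S)-5-bromo-2-(3,4-dimethoxyphenyl)-3-(dimethoxymethyl)-7-methoxy-2,3-dihydro-1-benzofuran (trans) | COc1ccc([C@H]2Oc3c(OC)cc(Br)cc3[C@@H]2C(OC)OC)cc1OC | intermediate
7 | (2S,3S)-5-bromo-2-(3,4-dimethoxyphenyl)-7-methoxy-2,3-dihydro-1-benzofuran-3-carbaldehyde (trans) | COc1ccc([C@H]2Oc3c(OC)cc(Br)cc3[C@@H]2C=O)cc1OC | intermediate
8 | [(2S,3R)-5-bromo-2-(3,4-dimethoxyphenyl)-7-methoxy-2,3-dihydro-1-benzofuran-3-yl]methanol (trans) | COc1ccc([C@H]2Oc3c(OC)cc(Br)cc3[C@@H]2CO)cc1OC | intermediate
9 | tert-butyldimethyl{[(2E)-3-(4,4,5,5-tetramethyl-1,3,2-dioxaborolan-2-yl)prop-2-en-1-yl]oxy}silane | CC(C)(C)[Si](C)(C)OC/C=C/B1OC(C)(C)C(C)(C)O1 | starting material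
10 | [(2S,3R)-5-[(1E)-3-(tert-butyldimethylsilyloxy)prop-1-en-1-yl]-2-(3,4-dimethoxyphenyl)-7-methoxy-2,3-dihydro-1-benzofuran-3-yl]methanol | COc1ccc([C@H]2Oc3c(OC)cc(/C=C/CO[Si](C)(C)C(C)(C)C)cc3[C@@H]2CO)cc1OC | intermediate
11 | hierochin B, (2E)-3-[(2S,3R)-2-(3,4-dimethoxyphenyl)-3-(hydroxymethyl)-7-methoxy-2,3-dihydro-1-benzofuran-5-yl]prop-2-en-1-ol | COc1ccc([C@H]2Oc3c(OC)cc(/C=C/CO)cc3[C@@H]2CO)cc1OC | target

## Step count and least certain steps

Total: 7 steps. Longest linear sequence: 7 steps (1 to 11; 2 and 9 enter as purchased reagents).

**Step 3 (key step, proposed new method).**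
- What may go wrong: migration of the wrong group. In the all-axial conformer of 5 the C2–ring B bond, not C4–C4a, is antiperiplanar to C3–I, and ring B with its para-methoxy group is the intrinsically better migrating group, so a 1,2-shift of ring B from C2 to C3 can compete.
- Other leaks: direct displacement of the iodanyl group by solvent, dehydrogenation of the pyran ring, and attack of the oxidant on ring B. The sulfonic acid set free may also ionise C2–O1 of unreacted 4 and erode its configuration.
- Safety net: attack of iodine on the wrong face would matter less, since a cis product should converge to trans at aldehyde 7.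
- Fallback (sets out from 4, returns at 8): it moves the ring contraction to the ketone oxidation level, where it is established for 2-arylchroman-4-ones and where the shift of ring A produces a dialkoxycarbenium ion. Mukaiyama hydration of 4 (Mn(dpm)3 cat., PhSiH3, O2, iPrOH, 0 °C) puts the hydroxyl on the benzylic C4 and gives (2S)-6-bromo-2-(3,4-dimethoxyphenyl)-8-methoxychroman-4-ol F1 as a mixture of C4 epimers. MnO2 in CH2Cl2 oxidises it to (2S)-6-bromo-2-(3,4-dimethoxyphenyl)-8-methoxychroman-4-one F2. PhI(OAc)2 with H2SO4 in HC(OMe)3 contracts the ring of the enol ether formed in the flask to methyl (2S,3S)-5-bromo-2-(3,4-dimethoxyphenyl)-7-methoxy-2,3-dihydro-1-benzofuran-3-carboxylate F3. LiBH4 in THF reduces the ester to 8, so steps 3 to 5 are replaced.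

**Step 2.**
- What may go wrong: loss of configuration at C2 by reversible thermal electrocyclic opening of the pyran ring at the temperature the decarbonylation needs, and migration of the C3=C4 bond towards O1 by rhodium hydride species, which would destroy the stereocentre.
- Fallback (sets out from 1, returns at 4, bypassing 3): Wittig olefination and lactonisation of 1 with Ph3P=CHCO2Et in hot N,N-diethylaniline gives 6-bromo-8-methoxy-2H-chromen-2-one F4. iBu2AlH at −78 °C reduces it to 6-bromo-8-methoxy-2H-chromen-2-ol F5, and ethanol with pyridinium 4-methylbenzenesulfonate gives 6-bromo-2-ethoxy-8-methoxy-2H-chromene F6. Enantioselective addition of diethyl (3,4-dimethoxyphenyl)boronate to the benzopyrylium ion released from F6, under a chiral tartaric-acid-derived Brønsted acid with Yb(OTf)3, gives 4. The catalyst enantiomer is chosen to give the S configuration.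

**Step 1.**
- What may go wrong: low enantioselectivity. The electron-rich enal 2 gives a weakly electrophilic iminium ion, the conjugate addition is reversible, and the product can re-enter the catalytic cycle and racemise by retro-oxa-Michael opening.
- Fallback (sets out from 1 and 2, returns at 4): the stereocentre is set by allylic substitution instead of conjugate addition. Methylenation of 1 with Ph3P=CH2 (2.2 equiv, THF) gives 4-bromo-2-ethenyl-6-methoxyphenol F7. NaBH4 with CeCl3 reduces 2 to (E)-3-(3,4-dimethoxyphenyl)prop-2-en-1-ol F8, and ClCO2Me with pyridine gives its methyl carbonate F9. [Ir(cod)Cl]2 with a chiral phosphoramidite ligand joins the phenoxide of F7 to the branched position of F9 and gives 5-bromo-2-{[(1S)-1-(3,4-dimethoxyphenyl)prop-2-en-1-yl]oxy}-1-ethenyl-3-methoxybenzene F10. Ring-closing metathesis with the second-generation Grubbs catalyst RuCl2(=CHPh)(PCy3)(H2IMes) in CH2Cl2 at 40 °C closes the pyran and gives 4.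

**Step 6.**
- What may go wrong: slow oxidative addition into the electron-rich C5–Br bond, which leaves time for protodeboronation of 9 and for isomerisation of the allylic silyl ether by palladium hydride.
- Fallback (sets out from 8, returns at 11): Heck reaction of 8 with methyl acrylate (Pd(OAc)2, P(o-tol)3, Et3N, DMF, 100 °C) gives methyl (2E)-3-[(2S,3R)-2-(3,4-dimethoxyphenyl)-3-(hydroxymethyl)-7-methoxy-2,3-dihydro-1-benzofuran-5-yl]prop-2-enoate F11. iBu2AlH in CH2Cl2 at −78 °C reduces the ester to 11, so steps 6 and 7 are replaced.

## Further compounds

F1 | step 3 | (2S)-6-bromo-2-(3,4-dimethoxyphenyl)-8-methoxychroman-4-ol, mixture of C4 epimers | COc1ccc([C@@H]2CC(O)c3cc(Br)cc(OC)c3O2)cc1OC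
F2 | step 3 | (2S)-6-bromo-2-(3,4-dimethoxyphenyl)-8-methoxychroman-4-one | COc1ccc([C@@H]2CC(=O)c3cc(Br)cc(OC)c3O2)cc1OC
F3 | step 3 | methyl (2S,3S)-5-bromo-2-(3,4-dimethoxyphenyl)-7-methoxy-2,3-dihydro-1-benzofuran-3-carboxylate | COc1ccc([C@H]2Oc3c(OC)cc(Br)cc3[C@@H]2C(=O)OC)cc1OC
F4 | step 2 | 6-bromo-8-methoxy-2H-chromen-2-one | COc1cc(Br)cc2ccc(=O)oc12
F5 | step 2 | 6-bromo-8-methoxy-2H-chromen-2-ol (racemic) | COc1cc(Br)cc2C=CC(O)Oc12
F6 | step 2 | 6-bromo-2-ethoxy-8-methoxy-2H-chromene (racemic) | CCOC1C=Cc2cc(Br)cc(OC)c2O1
F7 | step 1 | 4-bromo-2-ethenyl-6-methoxyphenol | C=Cc1cc(Br)cc(OC)c1O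
F8 | step 1 | (E)-3-(3,4-dimethoxyphenyl)prop-2-en-1-ol | COc1ccc(/C=C/CO)cc1OC
F9 | step 1 | (E)-3-(3,4-dimethoxyphenyl)prop-2-en-1-yl methyl carbonate | COC(=O)OC/C=C/c1ccc(OC)c(OC)c1
F10 | step 1 | 5-bromo-2-{[(1S)-1-(3,4-dimethoxyphenyl)prop-2-en-1-yl]oxy}-1-ethenyl-3-methoxybenzene | COc1ccc([C@H](C=C)Oc2c(OC)cc(Br)cc2C=C)cc1OC
F11 | step 6 | methyl (2E)-3-[(2S,3R)-2-(3,4-dimethoxyphenyl)-3-(hydroxymethyl)-7-methoxy-2,3-dihydro-1-benzofuran-5-yl]prop-2-enoate | COc1ccc([C@H]2Oc3c(OC)cc(/C=C/C(=O)OC)cc3[C@@H]2CO)cc1OC
A1 | alternative 1 | anti secondary benzylic boronic ester of 1,2-dimethylacenaphthylene-1,2-diol, with ring B on the boron-bearing carbon and the protected ring A and a silyloxymethyl group on the next carbon | COc1ccc([C@H](B2O[C@@]3(C)c4cccc5cccc(c45)[C@@]3(C)O2)[C@@H](CO[Si](C)(C)C(C)(C)C)c2cc(C3OCCO3)cc(OC)c2OCOC)cc1OC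
A2 | alternative 2 | 2-[1-(tert-butyldimethylsilyloxy)-3-(3,4-dimethoxyphenyl)-3-(ethynyloxy)propan-2-yl]-4-[(tert-butyldimethylsilyloxy)methyl]furan, configuration as in the SMILES | COc1ccc([C@@H](OC#C)[C@@H](CO[Si](C)(C)C(C)(C)C)c2cc(CO[Si](C)(C)C(C)(C)C)co2)cc1OC
A3 | alternative 2 | trans-3,5-bis[(tert-butyldimethylsilyloxy)methyl]-2-(3,4-dimethoxyphenyl)-2,3-dihydro-1-benzofuran-7-ol | COc1ccc([C@H]2Oc3c(O)cc(CO[Si](C)(C)C(C)(C)C)cc3[C@@H]2CO[Si](C)(C)C(C)(C)C)cc1OC
A4 | alternative 3 | trans-5-(3,4-dimethoxyphenyl)-4-[(triisopropylsilyloxy)methyl]-2-(trimethylsilyloxy)-4,5-dihydrofuran | COc1ccc([C@H]2OC(O[Si](C)(C)C)=C[C@@H]2CO[Si](C(C)C)(C(C)C)C(C)C)cc1OC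
A5 | alternative 3 | methyl 3-bromo-2-oxo-2H-pyran-5-carboxylate | COC(=O)C1=COC(=O)C(Br)=C1
A6 | alternative 3 | methyl trans-7-bromo-2-(3,4-dimethoxyphenyl)-3-[(triisopropylsilyloxy)methyl]-2,3-dihydro-1-benzofuran-5-carboxylate | COc1ccc([C@H]2Oc3c(Br)cc(C(=O)OC)cc3[C@@H]2CO[Si](C(C)C)(C(C)C)C(C)C)cc1OC
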